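The route rests on disconnecting C1–C2 of the cyclopentane (C1–C5). A rhodium carbenoid at C2, made from the C3 diazo ketone on quaternary C4, inserts with retention into the ether-activated C1–H bond, which lies 1,5 to C2 through C3–C4–C5 on the cyclopropane-fused seven-membered ring (C1, C5–C10; cyclopropane C6–C7–C11). One operation closes the five-membered ring cis-fused and turns a secondary aryl ether into the tertiary one that direct etherification cannot give. The precursor carries methyl, pivaloyloxymethyl (C7′) and diazoacetyl on C4 and an α-aryloxy group on C1; C4 comes from a chair Claisen rearrangement, the oxepine from Friedel–Crafts closure afterwards.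

Key step: step 18

Remark: atom labels C1–C11 and C7′ are those of the target; α is the face of the cyclopropane carbon C11, β the opposite face.
Remark: a pivalate protects the C7′ oxygen because an ester oxygen 1,5 to the carbenoid carbon cannot trap it as a five-membered oxonium ylide, as a silyl or alkyl ether oxygen could; benzyl groups protect the phenol oxygens because hydrogenolysis spares the tertiary aryl ether and the cyclopropane.
Remark: if the cyclopropyl carbon rather than the methyl-bearing carbon migrates in step 3, the product is ketone 9 itself and steps 4–7 fall away.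
Remark: 3,5-bis(benzyloxy)phenol (19) is taken as purchasable.

Step 1
Reactants: 1 (+)-2-carene
Product: 2 cis-caran-trans-2-ol (hydroxyl on the later C5 trans to the cyclopropane CMe2; C10 methyl cis to it)
Conditions: BH3·THF, THF, 0 °C to rt; then NaOH, H2O2
Reagents that add atoms: hydrogen peroxide, OO
Why: Hydroboration–oxidation: borane adds syn from the face opposite the cyclopropane CMe2 group with boron on the less substituted alkene carbon, which sets C10 (methyl α) and gives the trans carbinol.

Step 2
Reactants: 2 cis-caran-trans-2-ol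
Product: 3 cis-caran-2-one
Conditions: Dess–Martin periodinane, NaHCO3, CH2Cl2, rt
Reagents that add atoms: none
Why: Dess–Martin oxidation of the secondary cyclopropylcarbinol under buffered conditions should leave the adjacent C10 stereocentre untouched.

Step 3
Reactants: 3 cis-caran-2-one
Product: 5 4,8,8-trimethylbicyclo[5.1.0]octan-2-one (C5 ketone; C10 methyl α), via α-silyl ketone 4 (not isolated)
Conditions: TMSCHN2, BF3·OEt2, CH2Cl2, −78 to −20 °C; then 1 M HCl, THF
Reagents that add atoms: (trimethylsilyl)diazomethane, C[Si](C)(C)C=[N+]=[N-]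
Why: Lewis-acid-promoted diazoalkane ring expansion (Tiffeneau–Demjanov type): the methyl-bearing secondary carbon, expected to migrate better than the cyclopropyl carbon, shifts with retention so that C10 keeps its configuration, and the α-silyl ketone loses silicon on acidic work-up.

Step 4
Reactants: 5 4,8,8-trimethylbicyclo[5.1.0]octan-2-one
Product: 6 4,8,8-trimethylbicyclo[5.1.0]oct-2-en-2-yl triflate (C5 enol triflate; C1=C5)
Conditions: KHMDS, THF, −78 °C; then PhNTf2
Reagents that add atoms: N-phenylbis(trifluoromethanesulfonimide), O=S(=O)(N(c1ccccc1)S(=O)(=O)C(F)(F)F)C(F)(F)F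
Why: Enolate O-triflation: C1 is the only enolisable position (C6–H is a cyclopropane bridgehead hydrogen), so a single enol triflate should form.

Step 5
Reactants: 6 enol triflate
Product: 7 4,8,8-trimethylbicyclo[5.1.0]oct-2-ene (C1=C5 alkene)
Conditions: Pd(OAc)2 (cat.), PPh3, HCO2H, Et3N, DMF, 60 °C
Reagents that add atoms: none
Why: Palladium-catalysed formate reduction of an enol triflate (oxidative addition, hydride transfer from formate, reductive elimination) removes the C5 oxygen and leaves the alkene.

Step 6
Reactants: 7 4,8,8-trimethylbicyclo[5.1.0]oct-2-ene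
Product: 8 4,8,8-trimethylbicyclo[5.1.0]octan-3-ol (C1 carbinol; configuration at C1 immaterial)
Conditions: 9-BBN, THF, 65 °C; then NaOH, H2O2
Reagents that add atoms: hydrogen peroxide, OO
Why: Hydroboration–oxidation: boron should go to C1, remote from the cyclopropane, because C5 is the more hindered alkene carbon and the one that best carries positive charge.

Step 7
Reactants: 8 4,8,8-trimethylbicyclo[5.1.0]octan-3-ol
Product: 9 4,8,8-trimethylbicyclo[5.1.0]octan-3-one (C1 ketone; C10 methyl α)
Conditions: Dess–Martin periodinane, NaHCO3, CH2Cl2, rt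
Reagents that add atoms: none
Why: Dess–Martin oxidation completes the 1,2-carbonyl transposition under neutral conditions that should not epimerise C10, now α to the carbonyl.

Step 8
Reactants: 9 4,8,8-trimethylbicyclo[5.1.0]octan-3-one
Product: 10 2,4,6-triisopropylbenzenesulfonylhydrazone of 9
Conditions: 2,4,6-triisopropylbenzenesulfonyl hydrazide, MeOH, rt
Reagents that add atoms: 2,4,6-triisopropylbenzenesulfonyl hydrazide, CC(C)c1cc(C(C)C)c(S(=O)(=O)NN)c(C(C)C)c1
Why: Hydrazone condensation prepares the ketone for a Shapiro reaction.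

Step 9
Reactants: 10 trisylhydrazone
Product: 11 3-iodo-4,8,8-trimethylbicyclo[5.1.0]oct-2-ene (C1 iodide; C1=C5)
Conditions: n-BuLi (2.2 equiv), THF, −78 to 0 °C; then I2, −78 °C
Reagents that add atoms: iodine, II
Why: Shapiro reaction: the second deprotonation takes the less substituted α-carbon C5, loss of sulfinate and N2 gives the C1 alkenyllithium, and iodine traps it without touching C10.

Step 10
Reactants: 12 prenyl acetate
Product: 13 (E)-4-acetoxy-2-methylbut-2-en-1-ol
Conditions: SeO2 (cat.), t-BuOOH, CH2Cl2, rt
Reagents that add atoms: tert-butyl hydroperoxide, CC(C)(C)OO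
Why: Riley allylic oxidation (ene reaction, then [2,3]-shift) hydroxylates the E-methyl group of the trisubstituted alkene and gives the E alcohol.

Step 11
Reactants: 13 (E)-4-acetoxy-2-methylbut-2-en-1-ol
Product: 14 (E)-4-acetoxy-2-methylbut-2-enyl pivalate
Conditions: PivCl, pyridine, DMAP (cat.), CH2Cl2, 0 °C
Reagents that add atoms: pivaloyl chloride, CC(C)(C)C(=O)Cl
Why: Acylation of the primary alcohol places the robust, non-nucleophilic ester on the later C7′ oxygen.

Step 12
Reactants: 14 (E)-4-acetoxy-2-methylbut-2-enyl pivalate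
Product: 15 (E)-4-hydroxy-2-methylbut-2-enyl pivalate
Conditions: K2CO3 (cat.), MeOH, 0 °C
Reagents that add atoms: none
Why: Base-catalysed transesterification: the acetate is methanolysed much faster than the hindered pivalate.

Step 13
Reactants: 11 alkenyl iodide; 15 (E)-4-hydroxy-2-methylbut-2-enyl pivalate
Product: 17 C1 ketone with β-C(CH3)(CH2OPiv)(CH=CH2) on C5, via allyl vinyl ether 16 (not isolated)
Conditions: CuI (10 mol %), 3,4,7,8-tetramethyl-1,10-phenanthroline, Cs2CO3, toluene, 80 °C then 120 °C
Reagents that add atoms: none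
Why: Copper-catalysed C–O coupling of the alkenyl iodide with the allylic alcohol followed by Claisen rearrangement: a chair transition state on the face away from the cyclopropane should place the new bond β at C5 and, with the E alkene (methyl axial), fix quaternary C4.

Step 14
Reactants: 17 Claisen ketone
Product: 18 C1 β-alcohol (hydroxyl cis to the C5 branch)
Conditions: L-Selectride, THF, −78 °C
Reagents that add atoms: none
Why: Bulky-hydride reduction: attack from the α face, opposite the quaternary branch on C5, should give the β-carbinol.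

Step 15
Reactants: 18 C1 β-alcohol; 19 3,5-bis(benzyloxy)phenol
Product: 20 C1 α-aryl ether (3,5-bis(benzyloxy)phenoxy trans to the C5 branch and cis to the C10 methyl)
Conditions: PBu3, ADDP, toluene, 0 to 60 °C
Reagents that add atoms: none
Why: Mitsunobu etherification: the phenoxide displaces the alkoxyphosphonium group by SN2 from the open α face, so C1 is inverted.

Step 16
Reactants: 20 C1 α-aryl ether
Product: 21 methyl ketone (C3 carbonyl and C2 methyl on C4)
Conditions: Pd(Quinox)Cl2 (cat.), AgSbF6 (cat.), aq. t-BuOOH, CH2Cl2, 0 °C to rt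
Reagents that add atoms: tert-butyl hydroperoxide, CC(C)(C)OO
Why: Wacker-type oxidation: Markovnikov oxypalladation of the terminal alkene gives the methyl ketone, so C3 and C2 both come from the vinyl group.

Step 17
Reactants: 21 methyl ketone
Product: 23 diazo ketone (C4 bearing methyl and CH2OPiv and C(=O)CHN2; C1 α-aryl ether), via trifluoroacetyl diketone 22 (not isolated)
Conditions: LiHMDS, THF, −78 °C; CF3CO2CH2CF3; then p-ABSA, Et3N, H2O, MeCN, rt
Reagents that add atoms: 4-acetamidobenzenesulfonyl azide, CC(=O)Nc1ccc(cc1)S(=O)(=O)N=[N+]=[N-]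
Why: Detrifluoroacetylative diazo transfer: the methyl group is the only enolisable site, Claisen condensation with the trifluoroacetate activates it, and the sulfonyl azide delivers N2 with loss of the trifluoroacetyl group.

Step 18
Reactants: 23 diazo ketone
Product: 24 cis-hydroazulen-3-one with the tertiary aryl ether at C1
Conditions: Rh2(OAc)4 (1 mol %), CH2Cl2, 40 °C, slow addition (0.01 M)
Reagents that add atoms: none
Why: Rh2(OAc)4 expels N2 from the diazo ketone to give an electrophilic rhodium carbenoid at C2, which inserts into the C1–H bond through a three-centre, hydride-transfer-like transition state in which the oxygen lone pair stabilises the positive charge building at C1. The closest known reaction type is the Rh(II)-catalysed 1,5 C–H insertion of α-diazo ketones into C–H bonds α to an ether oxygen, which gives cyclopentanones. The cyclopentanone ring C1–C2–C3–C4–C5 closes by C1–C2 bond formation in the 1,5 mode, the ring size these carbenoids prefer. Insertion proceeds with retention, so the existing C1 configuration (hydrogen β, cis to the C4 chain on C5) dictates the new quaternary centre and the cis ring fusion. C1–H must win over the other 1,5 C–H bond (C6–H, a strong cyclopropane bond), over the 1,4 hydrogens on the C4 methyl and on C7′, over the electron-rich arene and over ylide formation. Ether activation of C1–H, the ester in place of an ether oxygen at C7′, the weakly basic aryl ether oxygen and the eight-membered ring needed to reach the arene should secure this.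

Step 19
Reactants: 24 cis-hydroazulen-3-one
Product: 25 C3 alcohol (configuration at C3 immaterial)
Conditions: NaBH4, CeCl3·7H2O, MeOH, −40 to 0 °C
Reagents that add atoms: none
Why: Luche reduction: the cerium-assisted, weakly basic hydride reduces the hindered ketone without enolising it toward C2, which would expel the C1 aryloxide.

Step 20
Reactants: 25 C3 alcohol
Product: 26 C3 O-phenyl thiocarbonate
Conditions: PhOC(S)Cl, pyridine, DMAP, CH2Cl2, rt
Reagents that add atoms: O-phenyl chlorothionoformate, S=C(Cl)Oc1ccccc1
Why: Thioacylation of the secondary alcohol without a free alkoxide avoids pivaloyl migration and sets up radical deoxygenation.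

Step 21
Reactants: 26 C3 O-phenyl thiocarbonate
Product: 27 C3-deoxygenated aryl ether pivalate
Conditions: Bu3SnH, AIBN, toluene, 100 °C
Reagents that add atoms: none
Why: Barton–McCombie deoxygenation: the C3 radical is neither cyclopropylcarbinyl nor β to a leaving group, so it should simply abstract hydrogen.

Step 22
Reactants: 27 aryl ether pivalate
Product: 28 C7′ primary alcohol
Conditions: DIBAL-H, CH2Cl2, −78 °C
Reagents that add atoms: none
Why: Reductive cleavage of the pivalate by hydride needs neither acid nor alkoxide base, so the tertiary aryl ether and the cyclopropane are safe.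

Step 23
Reactants: 28 C7′ primary alcohol
Product: 29 C7′ aldehyde
Conditions: Dess–Martin periodinane, NaHCO3, CH2Cl2, rt
Reagents that add atoms: none
Why: Dess–Martin oxidation gives a neopentyl aldehyde that cannot enolise.

Step 24
Reactants: 29 C7′ aldehyde
Product: 31 oxepine with a 2-methylallyl group on C7′ (cis to the C4 methyl), via benzylic alcohol 30 (not isolated)
Conditions: BF3·OEt2, CH2Cl2, −78 to −30 °C; then trimethyl(2-methylallyl)silane, −78 to 0 °C
Reagents that add atoms: trimethyl(2-methylallyl)silane, C=C(C)C[Si](C)(C)C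
Why: Intramolecular Friedel–Crafts hydroxyalkylation (the ring carbon ortho to the ether oxygen attacks the activated aldehyde and closes the seven-membered ring), then Hosomi–Sakurai substitution of the ionised benzylic alcohol: the allylsilane should add to the planar cation from the exo face, away from the C2–C3 bridge, which sets C7′.

Step 25
Reactants: 31 2-methylallyl oxepine
Product: 32 isobutyl oxepine diphenol
Conditions: H2 (1 atm), Pd/C, EtOAc–MeOH, rt
Reagents that add atoms: none
Why: Catalytic hydrogenation saturates the 1,1-disubstituted alkene and hydrogenolyses both benzyl ethers in one operation, while the unconjugated cyclopropane and the non-benzylic C1–O bond should stay intact.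

Step 26
Reactants: 32 isobutyl oxepine diphenol
Product: 33 target (CNP0189833.2)
Conditions: POCl3, DMF, MeCN, 0 °C to rt; then H2O, 50 °C
Reagents that add atoms: N,N-dimethylformamide, CN(C)C=O; water, O
Why: Twofold Vilsmeier–Haack formylation: the two free ring positions, each ortho or para to the oxygen substituents, are the only sites open to the chloroiminium electrophile.

Compound list
1 | (+)-2-carene, (1S,6R)-3,7,7-trimethylbicyclo[4.1.0]hept-2-ene | CC1=C[C@H]2[C@@H](CC1)C2(C)C | starting material
2 | cis-caran-trans-2-ol (OH trans, 3-methyl cis to the CMe2 bridge) | C[C@H]1CC[C@@H]2[C@H]([C@@H]1O)C2(C)C | intermediate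
3 | cis-caran-2-one | C[C@H]1CC[C@@H]2[C@H](C1=O)C2(C)C | intermediate
4 | 4,8,8-trimethyl-3-(trimethylsilyl)bicyclo[5.1.0]octan-2-one | C[C@H]1CC[C@@H]2[C@H](C(=O)C1[Si](C)(C)C)C2(C)C | intermediate (not isolated)
5 | 4,8,8-trimethylbicyclo[5.1.0]octan-2-one (C5 ketone, 4-methyl cis to CMe2) | C[C@H]1CC[C@@H]2[C@H](C(=O)C1)C2(C)C | intermediate
6 | 4,8,8-trimethylbicyclo[5.1.0]oct-2-en-2-yl trifluoromethanesulfonate | C[C@H]1CC[C@@H]2[C@H](C(OS(=O)(=O)C(F)(F)F)=C1)C2(C)C | intermediate
7 | 4,8,8-trimethylbicyclo[5.1.0]oct-2-ene | C[C@H]1CC[C@@H]2[C@H](C=C1)C2(C)C | intermediate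
8 | 4,8,8-trimethylbicyclo[5.1.0]octan-3-ol (C3 epimers) | C[C@H]1CC[C@@H]2[C@H](CC1O)C2(C)C | intermediate
9 | 4,8,8-trimethylbicyclo[5.1.0]octan-3-one (C1 ketone, 4-methyl cis to CMe2) | C[C@H]1CC[C@@H]2[C@H](CC1=O)C2(C)C | intermediate
10 | 2,4,6-triisopropylbenzenesulfonylhydrazone of 9 | C[C@H]1CC[C@@H]2[C@H](CC1=NNS(=O)(=O)c1c(C(C)C)cc(C(C)C)cc1C(C)C)C2(C)C | intermediate
11 | 3-iodo-4,8,8-trimethylbicyclo[5.1.0]oct-2-ene | C[C@H]1CC[C@@H]2[C@H](C=C1I)C2(C)C | intermediate
12 | prenyl acetate | CC(C)=CCOC(C)=O | starting material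
13 | (E)-4-acetoxy-2-methylbut-2-en-1-ol | CC(=O)OC/C=C(\C)CO | intermediate
14 | (E)-4-acetoxy-2-methylbut-2-enyl pivalate | CC(=O)OC/C=C(\C)COC(=O)C(C)(C)C | intermediate
15 | (E)-4-hydroxy-2-methylbut-2-enyl pivalate | OC/C=C(\C)COC(=O)C(C)(C)C | intermediate
16 | allyl vinyl ether from 11 and 15 (C1 enol ether, C1=C5) | C[C@H]1CC[C@@H]2[C@H](C=C1OC/C=C(\C)COC(=O)C(C)(C)C)C2(C)C | intermediate (not isolated)
17 | 2-[2-methyl-1-(pivaloyloxy)but-3-en-2-yl]-4,8,8-trimethylbicyclo[5.1.0]octan-3-one (C1 ketone; C5 branch β, C10 methyl α) | C=C[C@](C)(COC(=O)C(C)(C)C)[C@@H]1C(=O)[C@@H](C)CC[C@@H]2[C@H]1C2(C)C | intermediate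
18 | C1 β-alcohol of 17 | C=C[C@](C)(COC(=O)C(C)(C)C)[C@@H]1[C@H](O)[C@@H](C)CC[C@@H]2[C@H]1C2(C)C | intermediate
19 | 3,5-bis(benzyloxy)phenol | Oc1cc(OCc2ccccc2)cc(OCc2ccccc2)c1 | starting material
20 | C1 α-[3,5-bis(benzyloxy)phenyl] ether with the vinyl branch on C5 | C=C[C@](C)(COC(=O)C(C)(C)C)[C@@H]1[C@@H](Oc2cc(OCc3ccccc3)cc(OCc3ccccc3)c2)[C@@H](C)CC[C@@H]2[C@H]1C2(C)C | intermediate
21 | methyl ketone (C4 bearing CH3, CH2OPiv and acetyl) | CC(=O)[C@](C)(COC(=O)C(C)(C)C)[C@@H]1[C@@H](Oc2cc(OCc3ccccc3)cc(OCc3ccccc3)c2)[C@@H](C)CC[C@@H]2[C@H]1C2(C)C | intermediate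
22 | trifluoroacetyl diketone of 21 | FC(F)(F)C(=O)CC(=O)[C@](C)(COC(=O)C(C)(C)C)[C@@H]1[C@@H](Oc2cc(OCc3ccccc3)cc(OCc3ccccc3)c2)[C@@H](C)CC[C@@H]2[C@H]1C2(C)C | intermediate (not isolated)
23 | diazo ketone on C4 with secondary aryl ether at C1 | [N-]=[N+]=CC(=O)[C@](C)(COC(=O)C(C)(C)C)[C@@H]1[C@@H](Oc2cc(OCc3ccccc3)cc(OCc3ccccc3)c2)[C@@H](C)CC[C@@H]2[C@H]1C2(C)C | intermediate
24 | cis-hydroazulen-3-one with tertiary aryl ether at C1 | c1ccccc1COc1cc(OCc2ccccc2)cc(O[C@]23CC(=O)[C@](C)(COC(=O)C(C)(C)C)[C@H]2[C@H]2[C@@H](CC[C@@H]3C)C2(C)C)c1 | intermediate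
25 | C3 alcohol of 24 (C3 epimers) | c1ccccc1COc1cc(OCc2ccccc2)cc(O[C@]23CC(O)[C@](C)(COC(=O)C(C)(C)C)[C@H]2[C@H]2[C@@H](CC[C@@H]3C)C2(C)C)c1 | intermediate
26 | C3 O-phenyl thiocarbonate | c1ccccc1COc1cc(OCc2ccccc2)cc(O[C@]23CC(OC(=S)Oc4ccccc4)[C@](C)(COC(=O)C(C)(C)C)[C@H]2[C@H]2[C@@H](CC[C@@H]3C)C2(C)C)c1 | intermediate
27 | C3-deoxygenated tertiary aryl ether with CH2OPiv on C4 | c1ccccc1COc1cc(OCc2ccccc2)cc(O[C@]23CC[C@](C)(COC(=O)C(C)(C)C)[C@H]2[C@H]2[C@@H](CC[C@@H]3C)C2(C)C)c1 | intermediate
28 | C7′ primary alcohol | c1ccccc1COc1cc(OCc2ccccc2)cc(O[C@]23CC[C@](C)(CO)[C@H]2[C@H]2[C@@H](CC[C@@H]3C)C2(C)C)c1 | intermediate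
29 | C7′ aldehyde | c1ccccc1COc1cc(OCc2ccccc2)cc(O[C@]23CC[C@](C)(C=O)[C@H]2[C@H]2[C@@H](CC[C@@H]3C)C2(C)C)c1 | intermediate
30 | oxepine benzylic alcohol at C7′ (C7′ epimers) | OC1c2c(OCc4ccccc4)cc(OCc4ccccc4)cc2O[C@]23CC[C@@]1(C)[C@H]2[C@H]1[C@@H](CC[C@@H]3C)C1(C)C | intermediate (not isolated)
31 | oxepine with 2-methylallyl on C7′, bis(benzyl ether) | C=C(C)C[C@H]1c2c(OCc4ccccc4)cc(OCc4ccccc4)cc2O[C@]23CC[C@@]1(C)[C@H]2[C@H]1[C@@H](CC[C@@H]3C)C1(C)C | intermediate
32 | isobutyl oxepine diphenol | CC(C)C[C@H]1c2c(O)cc(O)cc2O[C@]23CC[C@@]1(C)[C@H]2[C@H]1[C@@H](CC[C@@H]3C)C1(C)C | intermediate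
33 | CNP0189833.2 | CC(C)C[C@H]1c2c(O)c(C=O)c(O)c(C=O)c2O[C@]23CC[C@@]1(C)[C@H]2[C@H]1[C@@H](CC[C@@H]3C)C1(C)C | target

Total step count: 26. Longest linear sequence: 23 steps (steps 1–9 and 13–26); the three-step side-chain branch (steps 10–12) joins at step 13.

Steps most likely to fail

Step 18. The carbenoid may be lost before it reaches C1–H: by dimerisation, by attack on the benzyloxy-substituted arene, by insertion into the cyclopropane C6–H bond, or because the diazo transfer of step 17 does not go cleanly. The fallback makes the same α-oxo carbenoid without a diazo compound. It sets out from aryl ether 20. Lemieux–Johnson cleavage (OsO4 cat., NaIO4, 2,6-lutidine, dioxane–water) should give the C3 aldehyde F1. Homologation with the Ohira–Bestmann reagent (K2CO3, MeOH) should give the terminal alkyne F2. Gold(I)-catalysed oxidation of the alkyne with 8-methylquinoline N-oxide (bulky phosphine–gold(I) triflimide, DCE) generates the C2 α-oxo gold carbenoid, which should undergo the same 1,5 insertion into C1–H and return to the route at ketone 24.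

Step 15. Activation of the shielded β-hydroxyl may be slow, and elimination toward C5 may overtake substitution; in addition, step 14 may deliver the other carbinol epimer. The fallback forms the C–O bond at oxygen, with retention, instead of at carbon. It sets out from ketone 17. Equilibrating Meerwein–Ponndorf–Verley reduction (Al(O-i-Pr)3, i-PrOH, toluene, 80 °C) should give the more stable C1 α-alcohol F3, with the hydroxyl trans to the C5 branch. Palladium-catalysed C–O coupling with 1-bromo-3,5-bis(benzyloxy)benzene (allylpalladium chloride dimer, RockPhos, Cs2CO3, toluene, 90 °C) should then arylate the alkoxide and return to the route at aryl ether 20. The same coupling serves if step 14 gives the α-alcohol directly.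

Step 13. C–O coupling at the hindered alkenyl iodide may be slow, the iodide may be lost by reduction, and a competing boat transition state would erode control at C4. The fallback reaches the allyl vinyl ether by acid-catalysed exchange instead of metal-catalysed coupling and bypasses compounds 10 and 11. It sets out from ketone 9. Ketalisation (HC(OMe)3, MeOH, TsOH cat.) should give the dimethyl ketal F4. Heating F4 with alcohol 15 and catalytic propionic acid in xylene at 140 °C, with removal of methanol, should form allyl vinyl ether 16 in situ and rearrange it to ketone 17, where the route is rejoined; the C10 configuration would have to be checked after this acidic step.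

Further compounds
F1 | step 18 | C3 aldehyde on C4 (CH3, CH2OPiv, CHO) with the C1 α-aryl ether | O=C[C@](C)(COC(=O)C(C)(C)C)[C@@H]1[C@@H](Oc2cc(OCc3ccccc3)cc(OCc3ccccc3)c2)[C@@H](C)CC[C@@H]2[C@H]1C2(C)C
F2 | step 18 | terminal alkyne on C4 (CH3, CH2OPiv, C≡CH) with the C1 α-aryl ether | C#C[C@](C)(COC(=O)C(C)(C)C)[C@@H]1[C@@H](Oc2cc(OCc3ccccc3)cc(OCc3ccccc3)c2)[C@@H](C)CC[C@@H]2[C@H]1C2(C)C
F3 | step 15 | C1 α-alcohol, epimer of 18 | C=C[C@](C)(COC(=O)C(C)(C)C)[C@@H]1[C@@H](O)[C@@H](C)CC[C@@H]2[C@H]1C2(C)C
F4 | step 13 | dimethyl ketal of ketone 9 | C[C@H]1CC[C@@H]2[C@H](CC1(OC)OC)C2(C)C
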